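Target in the south run read 54.3 % at 1.04 d and then fell, and I wanted to know what the same charge would hold at 3.0 d if its target were born later.

all flasks: substrate 0.10 M

| flask | reagent | catalyst | remark | time |
|---|---|---|---|---|
| south | 1.8 equiv | 0.5 mol% | run made earlier |  |
| south-west | 1.8 equiv | 0.25 mol% | run made earlier |  |
| west | 1.8 equiv | 0.38 mol% | run made earlier |  |
| north | 0.90 equiv | 0.5 mol% | run made earlier |  |
| teal | 1.80 equiv | 0.5 mol% | everything together in a closed stirred flask, run for 3.0 d | 3.0 d |
| ochre | 1.80 equiv | 0.5 mol% | one stirred flow tank at steady state, fed with the mixture as stated, mean residence time 3.0 d |  |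
| blue | 1.80 equiv | 0.5 mol% | a single well-mixed tank run continuously and read at steady state, 30.0 d in it on average |  |
| green | 1.80 equiv (fed, over 3.00 d) | 0.5 mol% | all but reagent at the start; reagent goes in evenly over 3.00 d, the run ends at 3.0 d | 3.0 d |

| run | time / d | target / % | substrate / % |
|---|---|---|---|
| south | 0.500 | 37.7 | 14.9 |
| south | 1.04 | 54.3 | 1.9 |
| south | 1.67 | 50.7 | 0 |
| south | 2.08 | 43.3 | 1.2 |
| south | 2.50 | 36.5 | 0 |
| south | 3.00 | 28.6 | 0.7 |
| south-west | 0.250 | 6.7 | 61.7 |
| south-west | 0.500 | 17.2 | 37.8 |
| south-west | 0.833 | 30.6 | 20.4 |
| south-west | 1.25 | 43.6 | 9.3 |
| south-west | 2.00 | 53.9 | 2.6 |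
| south-west | 4.00 | 44.5 | 0.9 |
| west | 0.250 | 10.7 | 49.0 |
| west | 0.500 | 28.9 | 22.8 |
| west | 0.833 | 44.6 | 8.8 |
| west | 1.25 | 53.1 | 2.8 |
| west | 2.00 | 51.6 | 0.1 |
| west | 4.00 | 27.6 | 0 |
| north | 0.250 | 8.9 | 37.9 |
| north | 0.500 | 23.0 | 14.7 |
| north | 1.04 | 36.0 | 1.3 |
| north | 2.08 | 33.5 | 0.1 |
| north | 4.00 | 18.1 | 0 |

(scatter of a reading: 0.5 percentage points)

* the set-up with the highest amount of target at the outlet or at the end, in percent of the substrate put in ("none" if the first two lie within 2 percentage points) (teal / ochre / blue / green / none)
* amount of target at the outlet or at the end, in percent of the substrate put in, teal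
* amount of target at the outlet or at the end, in percent of the substrate put in, ochre
* amount of target at the outlet or at the end, in percent of the substrate put in, blue
* amount of target at the outlet or at the end, in percent of the substrate put in, green

- the stated concentrations are those of everything mixed, before any reaction; amounts are the same in each set-up
- what was read earlier has a scatter of 0.5 percentage points, one standard deviation
- the feed brings no volume worth counting
- the earlier runs were made in a closed, stirred flask

South is the neighbour of green: the charge and the end time match, and teal is south itself, which read 28.6 % at 3.00 d. Green differs in when the reagent arrives. That should matter. At 0.500 d north and south held nearly equal substrate (14.7 % and 14.9 %), yet north, with half the [reagent], read 23.0 % of target, less than the 37.7 % in south. So I took target's birth to follow the reagent.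

From the late fall in south, with substrate reading 1.2 %, I read an apparent target lifetime L, the time in which the target reading drops by a factor of e late in a run at 0.5 mol% of catalyst:

L = (3.00 d − 2.08 d) / ln(43.3 % / 28.6 %) = 2.22 d

My rule was that the share of target surviving, F, is the mean of exp(−age/L) over the ages that all the target born would have reached by the reading. The zero of my scale was even birth, which I took dosing to approach. For a tank, I took the ages from the residence-time distribution:

South, born near 1.04 d: F = 41.3 %

Green, ages spread evenly over 3.00 d: F = 54.8 %

Ochre, ages falling off exponentially with a mean of 3.0 d: F = 42.5 %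

Blue, ages falling off exponentially with a mean of 30.0 d: F = 6.89 %

So green should keep more of its target than south. I expected teal near its south reading, ochre under 42.5 %, blue near 6.89 %, and green highest, somewhat under 54.8 %, since I allowed that some substrate would not yet be target.

The forecast named green, with teal 28.5 %, ochre 32 %, blue 6 % and green 50 %, on the ground that “Green keeps reagent low early, slowing decay, and target forms late”.

The flask gave teal 28.8 %, ochre 27.6 %, blue 5.28 % and green 41.0 %, so green stood highest.

    substrate + catalyst → catalyst + intermediate (k = 320 /M/h)
    reagent + catalyst + intermediate → catalyst + target (k = 1200 /M²/h)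
    catalyst + target → catalyst + over-reaction product (k = 48.0 /M/h)

With the conversion of target into over-reaction product taken away, green stands at 86.7 %, so that step is a part of why green ends at 41.0 %. Green therefore kept 47.3 % of its target, where L had given 54.8 %. In blue the same step is the main reason for the shortfall: without it blue stands at 96.5 %. Blue therefore kept 5.47 %, where L of 2.22 d had given 6.89 %.

The numbers in the tables are calculated with made-up constants, noise included.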